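The numbers in the tables were generated by integration on assumed constants; scatter was added.

West and north-west get the same charges. They differ in when a molecule of free monomer enters: at the start in west, within the first 2.0 min in north-west, where the volume grows meanwhile.

| flask | free monomer | transfer agent | initiator | remark | time |
|---|---|---|---|---|---|
| dusk | 0.050 M (fed, over 2.0 min) | 0.015 M | 1.4 mM | run made earlier; the fed solution adds 0.50 times the starting volume |  |
| noon | 0.050 M (fed, over 2.0 min) | 0.015 M | 2.2 mM | run made earlier; the fed solution adds 0.50 times the starting volume |  |
| west | 0.050 M | 0.0150 M | 1.0 mM | everything together at the start, the whole solution of free monomer included, so that from the start the volume is larger by 0.50 times the starting volume | 12 min |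
| north-west | 0.050 M (fed, over 2.0 min) | 0.0150 M | 1.0 mM | the fed solution adds 0.50 times the starting volume | 12 min |

| run | time / min | monomer in chains / % | free monomer / % |
|---|---|---|---|
| dusk | 2.00 | 29.0 | 72.6 |
| dusk | 4.00 | 56.5 | 44.8 |
| dusk | 5.00 | 61.6 | 38.4 |
| dusk | 8.00 | 73.4 | 28.9 |
| noon | 2.00 | 35.9 | 63.0 |
| noon | 4.00 | 67.4 | 32.6 |
| noon | 5.00 | 76.4 | 24.9 |
| noon | 8.00 | 86.6 | 15.3 |

(scatter of a reading: 1 percentage point)

- charges are per starting volume, the dose included; the dosed solution carries all of it
- what was read earlier has a scatter of 1 percentage point, one standard deviation
- steps that have been proposed: living end + transfer agent -> dead chain; free monomer + living end -> monomer in chains + living end; 2 living end <-> resting dimer; free monomer + initiator -> living end + monomer in chains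

- the winner by amount of monomer in chains, in percent of the free monomer charged; "neither" if no more than 2 percentage points parts them (west / north-west / neither)
- how much monomer in chains is there at the end, in percent of the free monomer charged: west
- how much monomer in chains is there at the end, in percent of the free monomer charged: north-west

Follow one molecule of free monomer. I assume its risk of joining a chain is pseudo-first-order: it depends on the living ends around it, not on other free monomer. Its chance of staying free is then exp(−exposure), where exposure is that risk summed over time.

From 2.00 min to 8.00 min, noon's exposure over dusk's is 1.54, and their initiator ratio is 1.57. So I scale exposure with initiator. Summed over both runs, these readings fade with time: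

2.00 min to 5.00 min: 1.57

5.00 min to 8.00 min: 0.771

time constant, as read: 4.24 min

At 1.0 mM, exposure from the end of the feed to 12 min is then 0.776.

Now take two extremes. If all the monomer entered at the end of the feed, chains would hold 54.0%. If it all entered at the start, it would also take the early exposure S. That second case is west, if I grant west the same early exposure.

North-west lies between: each fed molecule enters between those moments. Extending the dusk and noon readings in a straight line to 1.0 mM gives an estimate of 77.4% free at the end of the feed. I take the risk as steady over the feed, and the average molecule enters mid-feed, so:

S = 0.512

west: 72.4% in chains

north-west: 64.4% in chains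

The forecast, above my figures, gives west, with 73% for west and 67% for north-west, since west “initiates sooner and loses no time to feeding”.

The flasks give west: 70.7% in west, 64.5% in north-west.

    living end + transfer agent → dead chain (kL = 0.635 L mol⁻¹ s⁻¹)
    free monomer + living end → monomer in chains + living end, rate k2*[living end]*[free monomer] (k = 11.4 L mol⁻¹ s⁻¹)
    2 living end ⇌ resting dimer (K = 568 L mol⁻¹, k = 33.7 L mol⁻¹ s⁻¹)
    free monomer + initiator → living end + monomer in chains (k = 2.89 L mol⁻¹ s⁻¹)

North-west fell from 78.0% free at 2.00 min to 35% at 12.0 min, an exposure of 0.788 against my 0.776. A second flask, west with 0.037 M of transfer agent, tests the quantity: if exposure goes inversely with transfer agent, my west exposure 1.29 shrinks to 0.522, so 59.3% free, and that flask holds 59.9% free at 12.0 min. West itself has not quite come to rest, with 1.65 × 10⁻⁵ M of living end at 12.0 min. Left until 120 min, west takes 0.0325 more exposure and reaches 71.6%. North-west reaches 65.8% by 120 min.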